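**Retrosynthetic overview**

1. Numbering (briarane): C1 is the quaternary ring-fusion carbon (C15 methyl), C2–C9 complete the ten-membered ring B (C16 is the exocyclic methylene on C5), C10 is the ring-fusion CH, ring A is C1/C10/C11 (C20 methyl)/C12 (ketone)/C13/C14 (butanoate), and the lactone is C7–O–C19(=O)–C17(C18)–C8. The esters and the C6 chloride (OH to Cl with inversion) are added last; the γ-lactone comes from a samarium Reformatsky closure (C17–C8); ring B is closed at C5–C6 by a Nozaki–Hiyama–Kishi reaction.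
2. Ring A is carried as a 1-silyloxybicyclo[3.1.0]hexane and is unveiled late by strain-release oxidative cleavage of the extra bond C12–C14 (C12 becomes the ketone, C14 takes oxygen). The feature that allows this is the 1,3-relation of the C12 carbonyl and the C14 oxygen across the C13 methylene in ring A: a β-oxygenated cyclohexanone is a ring-expanded cyclopropanol.
3. The cyclopropanol is made in the key step, an intramolecular Kulinkovich reaction between a δ-lactone carbonyl (C12, tethered through O to C8) and the vinyl group C13=C14 on quaternary C1. It forms C12–C13 and the temporary bond C12–C14 and opens the lactone tether to free C8–OH.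
4. Stereochemical relay: C9 is bought ((R)-but-3-ene-1,2-diol). A Diels–Alder reaction of the derived α-methyl δ-lactone with a 1,3-dioxygenated pentadiene sets C1, C2, C10 and C11 in one event; the cyclohexene so formed is a temporary ring, cut by ozonolysis into C3 and C12. C7 is set by reagent-controlled alkoxyallylboration, and C6, C8, C17 and C14 by substrate control.
5. Order of ring formation: δ-lactone (metathesis), temporary cyclohexene (Diels–Alder), second δ-lactone (C12/C8), cyclopropane plus cyclopentane (key step), ring B, γ-lactone, ring A (ring expansion).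

Key step: step 11

Remark on the chemistry: the configurations at C12/C14 of the cyclopropanol (compounds 15–34) and at C8 before its oxidation (18–31) are drawn as expected but are inconsequential, because step 29 and step 27 erase them.

**Route**

Step 1
Reactants: 1 (R)-but-3-ene-1,2-diol
Product: 2 (R)-2-hydroxybut-3-en-1-yl 2-methylprop-2-enoate
Conditions: methacryloyl chloride (1.0 equiv), 2,4,6-collidine, CH2Cl2, −78 °C
Reagents that add atoms: methacryloyl chloride, C=C(C)C(=O)Cl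
Why: Selective acylation of the primary hydroxyl of a 1,2-diol by an acid chloride with a hindered pyridine base at low temperature; the bought C9 stereocentre is untouched.

Step 2
Reactants: 2 (R)-2-hydroxybut-3-en-1-yl 2-methylprop-2-enoate
Product: 3 (R)-2-[(tert-butyldimethylsilyl)oxy]but-3-en-1-yl 2-methylprop-2-enoate
Conditions: t-BuMe2SiCl, imidazole, DMF, 25 °C
Reagents that add atoms: tert-butyldimethylsilyl chloride, CC(C)(C)[Si](C)(C)Cl
Why: Standard silylation of the secondary allylic alcohol.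

Step 3
Reactants: 3 (R)-2-[(tert-butyldimethylsilyl)oxy]but-3-en-1-yl 2-methylprop-2-enoate
Product: 4 (R)-5-[(tert-butyldimethylsilyl)oxy]-3-methyl-5,6-dihydro-2H-pyran-2-one
Conditions: second-generation Grubbs catalyst (H2IMes)(PCy3)Cl2Ru=CHPh (5 mol %), PhMe, 80 °C
Reagents that add atoms: none
Why: Ring-closing metathesis of the methacrylate with the allylic vinyl group should give the trisubstituted C1=C10 bond of the α-methyl δ-lactone and release ethene.

Step 4
Reactants: 5 pent-1-yn-3-one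
Product: 6 (E)-1-[(4-methoxybenzyl)oxy]pent-1-en-3-one
Conditions: 4-methoxybenzyl alcohol, PMe3 (10 mol %), CH2Cl2, 0 → 25 °C
Reagents that add atoms: 4-methoxybenzyl alcohol, COc1ccc(CO)cc1
Why: Phosphine-catalysed conjugate addition of an alcohol to an ynone, which should give the (E)-β-alkoxy enone.

Step 5
Reactants: 6 (E)-1-[(4-methoxybenzyl)oxy]pent-1-en-3-one
Product: 7 (1E,3Z)-3-[(tert-butyldimethylsilyl)oxy]-1-[(4-methoxybenzyl)oxy]penta-1,3-diene
Conditions: t-BuMe2SiOTf, Et3N, Et2O, 0 °C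
Reagents that add atoms: tert-butyldimethylsilyl trifluoromethanesulfonate, CC(C)(C)[Si](C)(C)OS(=O)(=O)C(F)(F)F
Why: Soft enolisation of the ethyl ketone with a silyl triflate and an amine should give the (Z)-silyl enol ether, i.e. the diene with both terminal substituents outside.

Step 6
Reactants: 4 (R)-5-[(tert-butyldimethylsilyl)oxy]-3-methyl-5,6-dihydro-2H-pyran-2-one; 7 (1E,3Z)-3-[(tert-butyldimethylsilyl)oxy]-1-[(4-methoxybenzyl)oxy]penta-1,3-diene
Product: 8 cis-fused Diels–Alder lactone (4,6-bis-silyloxy-8-(4-methoxybenzyloxy)-5,8a-dimethyl-hexahydroisochromen-1-one)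
Conditions: PhMe, 130 °C, sealed tube, BHT (cat.)
Reagents that add atoms: none
Why: Diels–Alder reaction of a 1,3-dioxygenated diene with an α,β-unsaturated δ-lactone, in which the methyl-bearing diene terminus should bond to the β-carbon C10 and the PMBO-bearing terminus to C1, on the lactone face anti to the C9 silyl ether and endo to the lactone carbonyl, so that C1, C2, C10 and C11 are set together relative to C9.

Step 7
Reactants: 8 cis-fused Diels–Alder lactone
Product: 9 C14 lactol of 8 (anomer mixture)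
Conditions: i-Bu2AlH (1.1 equiv), CH2Cl2, −78 °C; Rochelle salt work-up
Reagents that add atoms: none
Why: Partial reduction of a lactone to the lactol with diisobutylaluminium hydride at low temperature; the silyl enol ether and the ethers are inert.

Step 8
Reactants: 9 C14 lactol of 8
Product: 10 C1-vinyl cyclohexene with free C8 hydroxyl
Conditions: Ph3PCH3Br, KN(SiMe3)2, THF, 0 → 25 °C
Reagents that add atoms: methylenetriphenylphosphorane (made in the flask), C=P(c1ccccc1)(c1ccccc1)c1ccccc1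
Why: Wittig methylenation of the lactol through its open hydroxy-aldehyde form should turn C14 into the vinyl group C14=C13 and free the C8 hydroxyl.

Step 9
Reactants: 10 C1-vinyl cyclohexene with free C8 hydroxyl
Product: 13 δ-lactone (C12 carbonyl, O–C8) with free C3 hydroxyl, via aldehyde silyl ester 11 (not isolated), via seco acid 12 (not isolated)
Conditions: O3 (1 equiv), CH2Cl2/MeOH, NaHCO3, −78 °C; NaBH4, −78 → 0 °C; aq. citric acid; PPTS, PhH, 50 °C
Reagents that add atoms: ozone, [O-][O+]=O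
Why: Ozonolysis should be chemoselective for the electron-rich silyl enol ether over the neopentyl vinyl group and cut the temporary cyclohexene into C3 (aldehyde, reduced in the same flask) and C12 (silyl ester), after which the C12 acid lactonises onto the free C8 hydroxyl.

Step 10
Reactants: 13 δ-lactone with free C3 hydroxyl
Product: 14 C2/C3 4-methoxybenzylidene acetal of 13
Conditions: DDQ (1.2 equiv), 4 Å molecular sieves, CH2Cl2, 0 °C
Reagents that add atoms: none
Why: Anhydrous DDQ should oxidise the PMB ether to its oxocarbenium ion, which the neighbouring C3 hydroxyl traps as the 4-methoxybenzylidene acetal (known oxidative acetalisation of 1,2-diol mono-PMB ethers).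

Step 11
Reactants: 14 C2/C3 4-methoxybenzylidene acetal of 13
Product: 15 1-hydroxybicyclo[3.1.0]hexane (C12 carbinol, C13 methylene, C14) with free C8 hydroxyl
Conditions: ClTi(OiPr)3 (1.2 equiv), c-C5H9MgCl (4.5 equiv, slow addition), THF, 25 °C
Reagents that add atoms: none
Why: Intramolecular Kulinkovich reaction in its olefin-exchange form: the Grignard reagent turns ClTi(OiPr)3 into a divalent titanium–cyclopentene complex (titanacyclopropane), which exchanges cyclopentene for the terminal C13=C14 vinyl group; the lactone carbonyl C12 inserts into the Ti–C13 bond (forming C12–C13 and a six-membered carbocycle within a bridged oxatitanacycle), the C8 alkoxide is expelled to leave a β-titanio ketone, and the Ti–C14 bond adds to the new C12 ketone. The closest known reaction type is the titanium-mediated cyclopropanation of ω-alkenyl esters to bicyclo[n.1.0]alkan-1-ols and of lactones to hydroxyalkyl cyclopropanols. Rings closed: the cyclopropane (C12–C13 by carbonyl insertion, then C12–C14 by 3-exo-trig addition) and with it the cyclopentane C12–C11–C10–C1–C14 (5-exo attack of C14 on C12), while the δ-lactone tether is opened in the same operation. New stereocentres C12 and C14: cis fusion is enforced by the bicycle and the methylene should form anti to the C15 and C20 methyl groups, but both centres are cleared in step 29, so no selectivity is demanded of them, and C1, C2, C9, C10 and C11 are untouched. The selectivity needed is chemoselectivity for intramolecular exchange and insertion over attack of the cyclopentene titanacycle on the lactone, which should be secured by the single terminal alkene held three atoms from the only carbonyl group and by slow addition of the Grignard reagent.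

Step 12
Reactants: 15 1-hydroxybicyclo[3.1.0]hexane with free C8 hydroxyl
Product: 16 bis(triethylsilyl) ether of 15 (cyclopropanol O and C8 O)
Conditions: Et3SiCl, imidazole, DMAP, DMF, 40 °C
Reagents that add atoms: chlorotriethylsilane, CC[Si](Cl)(CC)CC
Why: Silylation of both hydroxyls with the silyl chloride, which is chosen because silyl triflates would cleave the benzylidene acetal.

Step 13
Reactants: 16 bis(triethylsilyl) ether of 15
Product: 17 C8 aldehyde
Conditions: (COCl)2, DMSO, CH2Cl2, −78 → −30 °C; Et3N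
Reagents that add atoms: none
Why: Swern conditions convert a primary triethylsilyl ether directly into the aldehyde while secondary and tertiary silyl ethers stay (known selective oxidative desilylation).

Step 14
Reactants: 17 C8 aldehyde
Product: 18 syn alkoxyallylation product (C8–OH, C7–OMOM, C6=CH2)
Conditions: CH2=CHCH2OCH2OMe, s-BuLi, THF, −78 °C; (+)-Ipc2BOMe; BF3·OEt2; 17, −78 °C; NaOH, H2O2
Reagents that add atoms: 3-(methoxymethoxy)prop-1-ene, C=CCOCOC
Why: Asymmetric γ-alkoxyallylboration, in which the (Z)-γ-(methoxymethoxy)allyl diisopinocampheylborane should add through a chair transition state to give the syn 1,2-diol monoether with the C7 configuration fixed by the reagent (re-face attack on C8).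

Step 15
Reactants: 18 syn alkoxyallylation product
Product: 20 C8/C6 diol, via hydroxy aldehyde 19 (not isolated)
Conditions: OsO4 (2 mol %), NaIO4, 2,6-lutidine, dioxane/H2O, 25 °C; NaBH4, MeOH, 0 °C
Reagents that add atoms: sodium periodate (terminal oxidant, oxygen delivered through OsO4), [Na+].[O-][I](=O)(=O)=O
Why: Dihydroxylation–periodate cleavage of the only alkene and borohydride reduction in the same flask should give the primary C6 alcohol.

Step 16
Reactants: 20 C8/C6 diol
Product: 21 C8,C6-bis(triethylsilyl) ether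
Conditions: Et3SiCl, imidazole, DMAP, DMF, 40 °C
Reagents that add atoms: chlorotriethylsilane, CC[Si](Cl)(CC)CC
Why: Silylation of the primary and the secondary hydroxyl, giving a primary ether that step 21 can oxidise selectively.

Step 17
Reactants: 21 C8,C6-bis(triethylsilyl) ether
Product: 22 C2 PMB ether with free primary C3 hydroxyl
Conditions: i-Bu2AlH (3 equiv), CH2Cl2, −78 → −20 °C
Reagents that add atoms: none
Why: Reductive opening of a 4-methoxybenzylidene acetal with diisobutylaluminium hydride, which coordinates the less hindered primary oxygen and should leave the PMB group on the secondary C2 oxygen.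

Step 18
Reactants: 22 C2 PMB ether with free primary C3 hydroxyl
Product: 23 C3 aldehyde
Conditions: Dess–Martin periodinane, NaHCO3, CH2Cl2, 0 → 25 °C
Reagents that add atoms: none
Why: Buffered Dess–Martin oxidation of a primary alcohol, mild enough for the silyloxycyclopropane and the α-alkoxy aldehyde.

Step 19
Reactants: 23 C3 aldehyde
Product: 24 (E)-enone (C3=C4, C5 ketone, C16 methyl)
Conditions: Ph3P=CHC(O)CH3, PhMe, 80 °C
Reagents that add atoms: 1-(triphenylphosphoranylidene)propan-2-one, CC(=O)C=P(c1ccccc1)(c1ccccc1)c1ccccc1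
Why: Wittig reaction with a stabilised ylide, which should give the (E)-enone under neutral conditions and adds C4, C5 and C16.

Step 20
Reactants: 24 (E)-enone
Product: 25 2-triflyloxy-1,3-diene (C5–OTf, C5=C16)
Conditions: KN(SiMe3)2 (1.1 equiv), THF, −78 °C; PhNTf2
Reagents that add atoms: N-phenylbis(trifluoromethanesulfonimide), O=S(=O)(N(c1ccccc1)S(=O)(=O)C(F)(F)F)C(F)(F)F
Why: Kinetic deprotonation of the methyl ketone at C16 and O-triflation of the enolate; no ester or ketone other than the enone is present.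

Step 21
Reactants: 25 2-triflyloxy-1,3-diene
Product: 26 C6 aldehyde
Conditions: (COCl)2, DMSO, CH2Cl2, −78 → −30 °C; Et3N
Reagents that add atoms: none
Why: Selective Swern oxidation of the primary triethylsilyl ether to the aldehyde, as in step 13; the secondary and tertiary silyl ethers and the dienyl triflate stay.

Step 22
Reactants: 26 C6 aldehyde
Product: 27 ring B carbinol (ten-membered ring, 6β-OH, (3E), C5=C16)
Conditions: CrCl2 (10 equiv), NiCl2 (10 mol %), DMSO/THF 4:1, 25 °C, 0.002 M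
Reagents that add atoms: none
Why: Intramolecular Nozaki–Hiyama–Kishi reaction, in which zerovalent nickel inserts into the dienyl triflate, transmetalation gives the trivalent alkenylchromium species, and this adds to the C6 aldehyde at high dilution to close ring B, with chelation of chromium between the aldehyde and the C7 MOM ether expected to favour the 6,7-syn alcohol.

Step 23
Reactants: 27 ring B carbinol
Product: 28 6α-chloride
Conditions: Cl3CC(O)CCl3, PPh3, CH2Cl2, −20 → 0 °C
Reagents that add atoms: hexachloroacetone, ClC(Cl)(Cl)C(=O)C(Cl)(Cl)Cl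
Why: Hexachloroacetone/triphenylphosphine converts allylic alcohols into chlorides by SN2 displacement of the oxyphosphonium ion, i.e. with inversion at C6 and without allylic transposition.

Step 24
Reactants: 28 6α-chloride
Product: 29 C7 alcohol
Conditions: Me2BBr, CH2Cl2, −78 °C; aq. NaHCO3/THF
Reagents that add atoms: none
Why: Dimethylboron bromide cleaves methoxymethyl ethers at −78 °C through the bromomethyl ether and should leave silyl ethers, the PMB ether and the allylic chloride alone.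

Step 25
Reactants: 29 C7 alcohol
Product: 30 C7 2-bromopropanoate
Conditions: 2-bromopropanoyl bromide, pyridine, CH2Cl2, 0 °C
Reagents that add atoms: 2-bromopropanoyl bromide, CC(Br)C(=O)Br
Why: Acylation of the only free hydroxyl; the bromide-bearing centre is destroyed in step 28, so the racemic reagent suffices.

Step 26
Reactants: 30 C7 2-bromopropanoate
Product: 31 C8 alcohol
Conditions: HF·pyridine, pyridine, THF, 0 °C
Reagents that add atoms: none
Why: Buffered HF·pyridine should remove the secondary triethylsilyl ether faster than the tertiary cyclopropyl triethylsilyl ether and the TBS ether.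

Step 27
Reactants: 31 C8 alcohol
Product: 32 C8 ketone
Conditions: Dess–Martin periodinane, NaHCO3, CH2Cl2, 0 °C
Reagents that add atoms: none
Why: Buffered Dess–Martin oxidation to the α-acyloxy ketone without acyl migration or epimerisation at C7.

Step 28
Reactants: 32 C8 ketone
Product: 33 γ-lactone (C8–OH, C18 methyl) with ring A masked as the silyloxycyclopropane
Conditions: SmI2 (2.2 equiv), THF, −78 °C
Reagents that add atoms: none
Why: Samarium Reformatsky reaction, in which divalent samarium reduces the α-bromo ester to a trivalent samarium enolate that adds to the adjacent C8 ketone through a chelated chair-like transition state on the outer face of the macrocyclic ketone (5-exo-trig), expected to give the C8 hydroxyl and C18 methyl as drawn.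

Step 29
Reactants: 33 γ-lactone with masked ring A
Product: 36 14α-hydroxy-12-ketone (ring A formed), via free cyclopropanol 34 (not isolated), via hydroperoxy ketone 35 (not isolated)
Conditions: Bu4NF/AcOH (1:1), THF, 0 °C; Mn(acac)3 (5 mol %), O2 (1 atm), PhH, 25 °C; PPh3
Reagents that add atoms: dioxygen, O=O
Why: Aerobic oxidative ring expansion of a bicyclo[n.1.0]alkan-1-ol catalysed by trivalent manganese, in which β-scission of the strained C12–C14 bond gives the ring A ketone with a C14 radical that should take up O2 axially, anti to the axial C15 methyl of the chair locked by trans fusion to ring B, before triphenylphosphine reduces the hydroperoxide.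

Step 30
Reactants: 36 14α-hydroxy-12-ketone
Product: 37 14-butanoate
Conditions: (PrCO)2O, DMAP, pyridine, CH2Cl2, 0 °C
Reagents that add atoms: butanoic anhydride, CCCC(=O)OC(=O)CCC
Why: DMAP-catalysed acylation of the only secondary hydroxyl; the tertiary C8 hydroxyl should not react at 0 °C.

Step 31
Reactants: 37 14-butanoate
Product: 38 C2 alcohol
Conditions: DDQ, CH2Cl2/pH 7 buffer 10:1, 0 °C
Reagents that add atoms: none
Why: Oxidative cleavage of the PMB ether with DDQ in wet dichloromethane.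

Step 32
Reactants: 38 C2 alcohol
Product: 39 C2,C9 diol
Conditions: HF·pyridine, THF, 25 °C
Reagents that add atoms: none
Why: Fluoride cleavage of the hindered secondary TBS ether under non-basic conditions that should not enolise the C12 ketone or epimerise C11.

Step 33
Reactants: 39 C2,C9 diol
Product: 40 target CNP0283653.2
Conditions: Ac2O, pyridine, DMAP (cat.), CH2Cl2, 0 → 25 °C
Reagents that add atoms: acetic anhydride, CC(=O)OC(C)=O
Why: Acetylation of the two secondary hydroxyls at C2 and C9 while the tertiary C8 hydroxyl stays free.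

**Compound list**

1 | (R)-but-3-ene-1,2-diol | C=C[C@@H](O)CO | starting material
2 | (R)-2-hydroxybut-3-en-1-yl 2-methylprop-2-enoate | C=C[C@@H](O)COC(=O)C(C)=C | intermediate
3 | (R)-2-[(tert-butyldimethylsilyl)oxy]but-3-en-1-yl 2-methylprop-2-enoate | C=C[C@@H](O[Si](C)(C)C(C)(C)C)COC(=O)C(C)=C | intermediate
4 | (R)-5-[(tert-butyldimethylsilyl)oxy]-3-methyl-5,6-dihydro-2H-pyran-2-one (C14, C1, C15, C10, C9, C8) | CC1=C[C@@H](O[Si](C)(C)C(C)(C)C)COC1=O | intermediate
5 | pent-1-yn-3-one | CCC(=O)C#C | starting material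
6 | (E)-1-[(4-methoxybenzyl)oxy]pent-1-en-3-one | CCC(=O)/C=C/OCc1ccc(OC)cc1 | intermediate
7 | (1E,3Z)-3-[(tert-butyldimethylsilyl)oxy]-1-[(4-methoxybenzyl)oxy]penta-1,3-diene | C/C=C(O[Si](C)(C)C(C)(C)C)/C=C/OCc1ccc(OC)cc1 | intermediate
8 | cis-fused Diels–Alder lactone: 4,6-bis(TBS-oxy)-8-(PMB-oxy)-5,8a-dimethyl-3,4,4a,5,8,8a-hexahydro-1H-isochromen-1-one; C14 carbonyl, C2 OPMB and C11 methyl all cis, C9 OTBS trans to the C10–C11 bond | C1[C@@H](OCc2ccc(OC)cc2)[C@]3(C)[C@@H]([C@@H](O[Si](C)(C)C(C)(C)C)COC3=O)[C@@H](C)C(O[Si](C)(C)C(C)(C)C)=1 | intermediate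
9 | C14 lactol of 8 (anomer mixture) | C1[C@@H](OCc2ccc(OC)cc2)[C@]3(C)[C@@H]([C@@H](O[Si](C)(C)C(C)(C)C)COC3O)[C@@H](C)C(O[Si](C)(C)C(C)(C)C)=1 | intermediate
10 | C1-vinyl cyclohexene silyl enol ether with free C8 hydroxyl | C1[C@@H](OCc2ccc(OC)cc2)[C@](C=C)(C)[C@@H]([C@@H](O[Si](C)(C)C(C)(C)C)CO)[C@@H](C)C(O[Si](C)(C)C(C)(C)C)=1 | intermediate
11 | C3 aldehyde / C12 TBS ester from ozonolysis | O=C[C@@H](OCc1ccc(OC)cc1)[C@](C=C)(C)[C@@H]([C@@H](O[Si](C)(C)C(C)(C)C)CO)[C@@H](C)C(=O)O[Si](C)(C)C(C)(C)C | intermediate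
12 | seco acid (C3 and C8 primary alcohols, C12 acid) | OC[C@@H](OCc1ccc(OC)cc1)[C@](C=C)(C)[C@@H]([C@@H](O[Si](C)(C)C(C)(C)C)CO)[C@@H](C)C(=O)O | intermediate
13 | δ-lactone (C12 carbonyl, O–C8; C11 methyl trans to the C10 substituent) with C2 OPMB, free C3 hydroxyl and C1 vinyl | OC[C@@H](OCc1ccc(OC)cc1)[C@](C=C)(C)[C@@H]([C@@H](O[Si](C)(C)C(C)(C)C)COC2=O)[C@H]2C | intermediate
14 | C2/C3 4-methoxybenzylidene acetal of 13 (acetal carbon unassigned) | C1OC(c2ccc(OC)cc2)O[C@H]1[C@](C=C)(C)[C@@H]([C@@H](O[Si](C)(C)C(C)(C)C)COC3=O)[C@H]3C | intermediate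
15 | 1-hydroxybicyclo[3.1.0]hexane (C12 carbinol, C13 methylene, C14; cyclopentane C12–C11–C10–C1–C14) with free C8 hydroxyl | C1OC(c2ccc(OC)cc2)O[C@H]1[C@]3(C)[C@@H]([C@@H](O[Si](C)(C)C(C)(C)C)CO)[C@@H](C)[C@]4(O)C[C@H]34 | intermediate
16 | bis(triethylsilyl) ether of 15 | C1OC(c2ccc(OC)cc2)O[C@H]1[C@]3(C)[C@@H]([C@@H](O[Si](C)(C)C(C)(C)C)CO[Si](CC)(CC)CC)[C@@H](C)[C@]4(O[Si](CC)(CC)CC)C[C@H]34 | intermediate
17 | C8 aldehyde | C1OC(c2ccc(OC)cc2)O[C@H]1[C@]3(C)[C@@H]([C@@H](O[Si](C)(C)C(C)(C)C)C=O)[C@@H](C)[C@]4(O[Si](CC)(CC)CC)C[C@H]34 | intermediate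
18 | syn alkoxyallylation product (C8–OH, C7–OMOM, terminal alkene at C6) | C1OC(c2ccc(OC)cc2)O[C@H]1[C@]3(C)[C@@H]([C@@H](O[Si](C)(C)C(C)(C)C)[C@H](O)[C@@H](OCOC)C=C)[C@@H](C)[C@]4(O[Si](CC)(CC)CC)C[C@H]34 | intermediate
19 | C6 aldehyde with free C8 hydroxyl | C1OC(c2ccc(OC)cc2)O[C@H]1[C@]3(C)[C@@H]([C@@H](O[Si](C)(C)C(C)(C)C)[C@H](O)[C@@H](OCOC)C=O)[C@@H](C)[C@]4(O[Si](CC)(CC)CC)C[C@H]34 | intermediate
20 | C8/C6 diol | C1OC(c2ccc(OC)cc2)O[C@H]1[C@]3(C)[C@@H]([C@@H](O[Si](C)(C)C(C)(C)C)[C@H](O)[C@@H](OCOC)CO)[C@@H](C)[C@]4(O[Si](CC)(CC)CC)C[C@H]34 | intermediate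
21 | C8,C6-bis(triethylsilyl) ether | C1OC(c2ccc(OC)cc2)O[C@H]1[C@]3(C)[C@@H]([C@@H](O[Si](C)(C)C(C)(C)C)[C@H](O[Si](CC)(CC)CC)[C@@H](OCOC)CO[Si](CC)(CC)CC)[C@@H](C)[C@]4(O[Si](CC)(CC)CC)C[C@H]34 | intermediate
22 | C2 PMB ether, free primary C3 hydroxyl | OC[C@@H](OCc1ccc(OC)cc1)[C@]3(C)[C@@H]([C@@H](O[Si](C)(C)C(C)(C)C)[C@H](O[Si](CC)(CC)CC)[C@@H](OCOC)CO[Si](CC)(CC)CC)[C@@H](C)[C@]4(O[Si](CC)(CC)CC)C[C@H]34 | intermediate
23 | C3 aldehyde | O=C[C@@H](OCc1ccc(OC)cc1)[C@]3(C)[C@@H]([C@@H](O[Si](C)(C)C(C)(C)C)[C@H](O[Si](CC)(CC)CC)[C@@H](OCOC)CO[Si](CC)(CC)CC)[C@@H](C)[C@]4(O[Si](CC)(CC)CC)C[C@H]34 | intermediate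
24 | (E)-enone (C3=C4, C5 ketone, C16 methyl) | CC(=O)/C=C/[C@@H](OCc1ccc(OC)cc1)[C@]3(C)[C@@H]([C@@H](O[Si](C)(C)C(C)(C)C)[C@H](O[Si](CC)(CC)CC)[C@@H](OCOC)CO[Si](CC)(CC)CC)[C@@H](C)[C@]4(O[Si](CC)(CC)CC)C[C@H]34 | intermediate
25 | (3E)-2-triflyloxy-1,3-diene (C5–OTf, C5=C16) | C=C(OS(=O)(=O)C(F)(F)F)/C=C/[C@@H](OCc1ccc(OC)cc1)[C@]3(C)[C@@H]([C@@H](O[Si](C)(C)C(C)(C)C)[C@H](O[Si](CC)(CC)CC)[C@@H](OCOC)CO[Si](CC)(CC)CC)[C@@H](C)[C@]4(O[Si](CC)(CC)CC)C[C@H]34 | intermediate
26 | C6 aldehyde (dienyl triflate retained) | C=C(OS(=O)(=O)C(F)(F)F)/C=C/[C@@H](OCc1ccc(OC)cc1)[C@]3(C)[C@@H]([C@@H](O[Si](C)(C)C(C)(C)C)[C@H](O[Si](CC)(CC)CC)[C@@H](OCOC)C=O)[C@@H](C)[C@]4(O[Si](CC)(CC)CC)C[C@H]34 | intermediate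
27 | ring B carbinol: ten-membered ring, (3E), C5=C16, 6β-OH (6,7-syn to the MOM ether) | C=C1/C=C/[C@@H](OCc2ccc(OC)cc2)[C@]3(C)[C@@H]([C@@H](O[Si](C)(C)C(C)(C)C)[C@H](O[Si](CC)(CC)CC)[C@@H](OCOC)[C@@H]1O)[C@@H](C)[C@]4(O[Si](CC)(CC)CC)C[C@H]34 | intermediate
28 | 6α-chloride | C=C1/C=C/[C@@H](OCc2ccc(OC)cc2)[C@]3(C)[C@@H]([C@@H](O[Si](C)(C)C(C)(C)C)[C@H](O[Si](CC)(CC)CC)[C@@H](OCOC)[C@H]1Cl)[C@@H](C)[C@]4(O[Si](CC)(CC)CC)C[C@H]34 | intermediate
29 | C7 alcohol | C=C1/C=C/[C@@H](OCc2ccc(OC)cc2)[C@]3(C)[C@@H]([C@@H](O[Si](C)(C)C(C)(C)C)[C@H](O[Si](CC)(CC)CC)[C@@H](O)[C@H]1Cl)[C@@H](C)[C@]4(O[Si](CC)(CC)CC)C[C@H]34 | intermediate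
30 | C7 2-bromopropanoate (bromide epimers) | C=C1/C=C/[C@@H](OCc2ccc(OC)cc2)[C@]3(C)[C@@H]([C@@H](O[Si](C)(C)C(C)(C)C)[C@H](O[Si](CC)(CC)CC)[C@@H](OC(=O)C(C)Br)[C@H]1Cl)[C@@H](C)[C@]4(O[Si](CC)(CC)CC)C[C@H]34 | intermediate
31 | C8 alcohol | C=C1/C=C/[C@@H](OCc2ccc(OC)cc2)[C@]3(C)[C@@H]([C@@H](O[Si](C)(C)C(C)(C)C)[C@H](O)[C@@H](OC(=O)C(C)Br)[C@H]1Cl)[C@@H](C)[C@]4(O[Si](CC)(CC)CC)C[C@H]34 | intermediate
32 | C8 ketone | C=C1/C=C/[C@@H](OCc2ccc(OC)cc2)[C@]3(C)[C@@H]([C@@H](O[Si](C)(C)C(C)(C)C)C(=O)[C@@H](OC(=O)C(C)Br)[C@H]1Cl)[C@@H](C)[C@]4(O[Si](CC)(CC)CC)C[C@H]34 | intermediate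
33 | γ-lactone (C8–OH, C17 methyl as in the target) with ring A masked as the silyloxycyclopropane | C=C1/C=C/[C@@H](OCc2ccc(OC)cc2)[C@]3(C)[C@@H]([C@@H](O[Si](C)(C)C(C)(C)C)[C@]5(O)[C@@H](C)C(=O)O[C@H]5[C@H]1Cl)[C@@H](C)[C@]4(O[Si](CC)(CC)CC)C[C@H]34 | intermediate
34 | free cyclopropanol | C=C1/C=C/[C@@H](OCc2ccc(OC)cc2)[C@]3(C)[C@@H]([C@@H](O[Si](C)(C)C(C)(C)C)[C@]5(O)[C@@H](C)C(=O)O[C@H]5[C@H]1Cl)[C@@H](C)[C@]4(O)C[C@H]34 | intermediate
35 | 14α-hydroperoxy-12-ketone | C=C1/C=C/[C@@H](OCc2ccc(OC)cc2)[C@]3(C)[C@@H]([C@@H](O[Si](C)(C)C(C)(C)C)[C@]5(O)[C@@H](C)C(=O)O[C@H]5[C@H]1Cl)[C@@H](C)C(=O)C[C@@H]3OO | intermediate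
36 | 14α-hydroxy-12-ketone | C=C1/C=C/[C@@H](OCc2ccc(OC)cc2)[C@]3(C)[C@@H]([C@@H](O[Si](C)(C)C(C)(C)C)[C@]5(O)[C@@H](C)C(=O)O[C@H]5[C@H]1Cl)[C@@H](C)C(=O)C[C@@H]3O | intermediate
37 | 14-butanoate | C=C1/C=C/[C@@H](OCc2ccc(OC)cc2)[C@]3(C)[C@@H]([C@@H](O[Si](C)(C)C(C)(C)C)[C@]5(O)[C@@H](C)C(=O)O[C@H]5[C@H]1Cl)[C@@H](C)C(=O)C[C@@H]3OC(=O)CCC | intermediate
38 | C2 alcohol | C=C1/C=C/[C@@H](O)[C@]3(C)[C@@H]([C@@H](O[Si](C)(C)C(C)(C)C)[C@]5(O)[C@@H](C)C(=O)O[C@H]5[C@H]1Cl)[C@@H](C)C(=O)C[C@@H]3OC(=O)CCC | intermediate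
39 | C2,C9 diol | C=C1/C=C/[C@@H](O)[C@]3(C)[C@@H]([C@@H](O)[C@]5(O)[C@@H](C)C(=O)O[C@H]5[C@H]1Cl)[C@@H](C)C(=O)C[C@@H]3OC(=O)CCC | intermediate
40 | CNP0283653.2 (2,9-diacetate, 14-butanoate, 6-chloride, 8-hydroxy lactone, 12-ketone) | C=C1/C=C/[C@@H](OC(C)=O)[C@]2(C)[C@@H]([C@@H](OC(C)=O)[C@]3(O)[C@@H](C)C(=O)O[C@H]3[C@H]1Cl)[C@@H](C)C(=O)C[C@@H]2OC(=O)CCC | target

**Totals and risks**

Total step count: 33. Longest linear sequence: 31 steps (steps 1–3 and 6–33; steps 4–5 make the diene).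

Steps most likely to fail:

Step 11. Olefin exchange at the neopentyl vinyl group may be slower than attack of the cyclopentene titanacycle on the lactone, so that the lactone is consumed without cyclisation. Fallback, from 14 back to 16: reduce the lactone with i-Bu2AlH to the C12 lactol F1 and methylenate it (Ph3P=CH2) to the diene alcohol F2, which has vinyl groups on C11 and on C1. Silylate (Et3SiCl, imidazole) to the triethylsilyl ether F3 and close the cyclopentene F4 (C12=C14) by ring-closing metathesis with the second-generation Grubbs catalyst (H2IMes)(PCy3)Cl2Ru=CHPh. Hydroboration with 9-BBN at the carbon remote from the quaternary centre, followed by oxidation, gives the cyclopentanol F5. Dess–Martin oxidation gives the cyclopentanone F6, and LiN(i-Pr)2/Et3SiCl gives the less substituted silyl enol ether F7. Simmons–Smith cyclopropanation (Et2Zn, CH2I2) then forms the C12–C13 and C13–C14 bonds and rejoins the route at 16.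

Step 29. The peroxyl radical may add to the ring B diene, or oxygen capture at C14 may occur on the wrong face. Fallback, from 33 back to 36: FeCl3 in DMF/pyridine should open the silyloxycyclopropane at the internal bond with chlorine transfer to give the ring-expanded β-chloro ketone F8, and NaOAc in MeOH removes HCl to give the cyclohexenone F9. Nucleophilic epoxidation (t-BuOOH, DBU) from the α-face, anti to the C15 methyl, gives the epoxy ketone F10. Reductive opening at the α-carbon with sodium phenylselenide ((PhSe)2, NaBH4, AcOH, EtOH) returns to 36.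

Step 22. Oligomerisation may compete with ten-membered ring closure, and facial selectivity at C6 may be poor. Fallback, from 23 back to 27: methylenation (Ph3P=CH2) gives the C2 vinyl compound F11, and Swern oxidation of the primary silyl ether gives the C6 aldehyde F12. Chelation-controlled addition of buta-1,3-dien-2-ylmagnesium chloride gives the dienyl carbinol F13 (C6 hydroxyl syn to the C7 MOM ether). Diene–ene ring-closing metathesis with the second-generation Grubbs catalyst (H2IMes)(PCy3)Cl2Ru=CHPh at high dilution forms C3=C4 and rejoins the route at 27.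

Further compounds
F1 | step 11 | C12 lactol of 14 | C1OC(c2ccc(OC)cc2)O[C@H]1[C@](C=C)(C)[C@@H]([C@@H](O[Si](C)(C)C(C)(C)C)COC3O)[C@H]3C
F2 | step 11 | diene alcohol (C12 vinyl on C11, C14 vinyl on C1, free C8 hydroxyl) | C1OC(c2ccc(OC)cc2)O[C@H]1[C@](C=C)(C)[C@@H]([C@@H](O[Si](C)(C)C(C)(C)C)CO)[C@@H](C)C=C
F3 | step 11 | C8 triethylsilyl ether of F2 | C1OC(c2ccc(OC)cc2)O[C@H]1[C@](C=C)(C)[C@@H]([C@@H](O[Si](C)(C)C(C)(C)C)CO[Si](CC)(CC)CC)[C@@H](C)C=C
F4 | step 11 | cyclopentene (C12=C14) | C1OC(c2ccc(OC)cc2)O[C@H]1[C@]3(C)[C@@H]([C@@H](O[Si](C)(C)C(C)(C)C)CO[Si](CC)(CC)CC)[C@@H](C)C=C3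
F5 | step 11 | cyclopentanol (C12–OH) | C1OC(c2ccc(OC)cc2)O[C@H]1[C@]3(C)[C@@H]([C@@H](O[Si](C)(C)C(C)(C)C)CO[Si](CC)(CC)CC)[C@@H](C)C(O)C3
F6 | step 11 | cyclopentanone (C12 ketone) | C1OC(c2ccc(OC)cc2)O[C@H]1[C@]3(C)[C@@H]([C@@H](O[Si](C)(C)C(C)(C)C)CO[Si](CC)(CC)CC)[C@@H](C)C(=O)C3
F7 | step 11 | triethylsilyl enol ether (C12=C14) | C1OC(c2ccc(OC)cc2)O[C@H]1[C@]3(C)[C@@H]([C@@H](O[Si](C)(C)C(C)(C)C)CO[Si](CC)(CC)CC)[C@@H](C)C(O[Si](CC)(CC)CC)=C3
F8 | step 29 | 14-chloro-12-ketone | C=C1/C=C/[C@@H](OCc2ccc(OC)cc2)[C@]3(C)[C@@H]([C@@H](O[Si](C)(C)C(C)(C)C)[C@]5(O)[C@@H](C)C(=O)O[C@H]5[C@H]1Cl)[C@@H](C)C(=O)CC3Cl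
F9 | step 29 | ring A enone (C13=C14) | C=C1/C=C/[C@@H](OCc2ccc(OC)cc2)[C@]3(C)[C@@H]([C@@H](O[Si](C)(C)C(C)(C)C)[C@]5(O)[C@@H](C)C(=O)O[C@H]5[C@H]1Cl)[C@@H](C)C(=O)C=C3
F10 | step 29 | 13α,14α-epoxy-12-ketone | C=C1/C=C/[C@@H](OCc2ccc(OC)cc2)[C@]3(C)[C@@H]([C@@H](O[Si](C)(C)C(C)(C)C)[C@]5(O)[C@@H](C)C(=O)O[C@H]5[C@H]1Cl)[C@@H](C)C(=O)[C@@H]6O[C@H]36
F11 | step 22 | C2 vinyl compound (C3=CH2) | C=C[C@@H](OCc1ccc(OC)cc1)[C@]3(C)[C@@H]([C@@H](O[Si](C)(C)C(C)(C)C)[C@H](O[Si](CC)(CC)CC)[C@@H](OCOC)CO[Si](CC)(CC)CC)[C@@H](C)[C@]4(O[Si](CC)(CC)CC)C[C@H]34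
F12 | step 22 | C6 aldehyde of F11 | C=C[C@@H](OCc1ccc(OC)cc1)[C@]3(C)[C@@H]([C@@H](O[Si](C)(C)C(C)(C)C)[C@H](O[Si](CC)(CC)CC)[C@@H](OCOC)C=O)[C@@H](C)[C@]4(O[Si](CC)(CC)CC)C[C@H]34
F13 | step 22 | dienyl carbinol (C6–OH, C5(=C16)–C4=CH2) | C=C[C@@H](OCc1ccc(OC)cc1)[C@]3(C)[C@@H]([C@@H](O[Si](C)(C)C(C)(C)C)[C@H](O[Si](CC)(CC)CC)[C@@H](OCOC)[C@H](O)C(=C)C=C)[C@@H](C)[C@]4(O[Si](CC)(CC)CC)C[C@H]34
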